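**Assumption:** 6-bromo-4-methoxy-1H-indole (1), (E)-N,N-dimethyl-2-nitroethen-1-amine (2) and 5-bromo-1H-pyrrole-2-carboxylic acid (5) are taken as purchasable catalogue compounds, so the 4-methoxy/6-bromo pattern and both bromine atoms enter with building blocks.

## The problem

Compound 9 is a row of three five-membered aza-aromatic rings without any stereocentre: a 6-bromo-4-methoxyindole is bound through C3 to C5 of an oxazole, whose C2 carries a 5-bromopyrrol-2-yl group and whose C4 carries only hydrogen. The meta pattern of the benzo ring (OMe at C4, Br at C6) cannot be written onto an indole by substitution, and the second bromine sits on a pyrrole; both are bought with the building blocks, so two different C(sp2)–Br bonds travel through every step. These bonds rule out the usual biaryl logic (zerovalent palladium or nickel, halogen–metal exchange) and any hydride or dissolving-metal reduction. The two free N–H groups and the very electron-rich 4-methoxyindole and pyrrole rings do not tolerate the quinone or hypervalent-iodine oxidants, or the hot dehydrating acids, with which oxazoles are normally closed. The new C–C bond at indole C3 must also be made next to the peri methoxy group at C4. The task is therefore to create the central oxazole between two sensitive halo-heteroarenes under metal-free, redox-neutral, non-dehydrating conditions.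

The feature that allows this is the substitution of the oxazole: C4 is unsubstituted, C5 bears the indol-3-yl donor and C2 is an acyl carbon bound to the pyrrole. N3–C4(H)=C5(indolyl) is atom for atom the N1–C5(H)=C4(indolyl) unit of a 4-(indol-3-yl)-1,2,3-triazole, and O1–C2 is a pyrrole-2-carbonyl group. The oxazole is thus an N1-acyl triazole that has lost its N2–N3 unit, and the indole nitrogen (through C2=C3) stabilises the positive charge that appears at C5 when this unit leaves.

## Retrosynthesis

**Disconnection 1 (9 ⇒ 8 ⇌ 7 ⇒ 4 + 6).** The oxazole bonds O1–C5 and C2–N3 are cut, and two nitrogen atoms are put back between oxazole N3 and C5. This gives the N1-acyl triazole 8, which equilibrates with its N2-acyl isomer 7 and is the acylation product of the NH-triazole 4 with the acid chloride 6. The neighbouring cuts are the biaryl bonds indole C3–oxazole C5 or oxazole C2–pyrrole C2 (cross-coupling beside two C–Br bonds), or O1–C5 alone (dehydration or dehydrogenation of an open-chain amide). Against these, the chosen cut needs no metal, oxidant or dehydrating agent, and it divides 9 into two halves of similar size that each carry one bromine. The forward reaction must acylate the triazole nitrogen in the presence of two other N–H groups and open 8 so that the indolyl-bearing carbon becomes oxazole C5.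

**Disconnection 2 (6 ⇒ 5).** The C–Cl bond of 6 is cut back to the commercial acid 5. The forward reaction must activate the acid without touching the NH-pyrrole ring.

**Disconnection 3 (4 ⇒ 3).** The triazole bonds C4–N3 and C5–N1 are cut. The three nitrogens come from azide ion and the two carbons are the olefinic carbons of the nitroalkene 3; its nitro group is the leaving group that makes the cycloadduct aromatic without an oxidant. The neighbouring cut, to a 3-ethynylindole, would need N-protection and several more steps. Compound 3 holds only the indole and a two-carbon side chain. The forward reaction must make azide add to a push–pull nitroalkene.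

**Disconnection 4 (3 ⇒ 1 + 2).** The bond from indole C3 to the side chain is cut. Forward, the nitroenamine 2 delivers both side-chain carbons and the nitro group in one acid-mediated substitution at C3, the innately nucleophilic carbon of 1. Formylation followed by nitroaldol condensation would take two steps. The forward reaction must attack C3 despite the peri methoxy group and leave C2, C5 and C7 alone.

## Roads not taken

**Alternative 1:** the most obvious route cuts only oxazole O1–C5 in the dehydrative sense. Indole 1 would be acylated at C3 and aminated to the α-amino ketone A1, which is acylated with 6 to the keto amide A2. The forward key step is a Robinson–Gabriel cyclodehydration of A2. The chosen plan is better for three reasons: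
- The ketone of A2 is a vinylogous amide (indole N1–C2=C3–C=O), made still less electrophilic by the 4-methoxy group. It cyclises only under forcing electrophilic activation, which the unprotected indole and pyrrole do not tolerate, so N-protection and deprotection would be added.
- A1 is a primary α-amino ketone that self-condenses and must be made through a reduction that spares the C–Br bond.
- The sequence is at least five linear steps against three.

**Alternative 2:** cut the biaryl bond indole C3–oxazole C5. The forward key step is a Suzuki–Miyaura coupling of the N-silylated 3-indolylboronate A3 with the 5-iodooxazole A4 under zerovalent palladium. The chosen plan is better for three reasons: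
- Each partner carries a C–Br bond, so only the rate difference between C–I and C–Br oxidative addition stands against oligomerisation.
- A3 is a peri-hindered, electron-rich heteroaryl boronate prone to protodeboronation.
- A4 needs its own multistep synthesis with selective halogenation of oxazole C5 beside a bromopyrrole, and the indole needs a protecting group.

**Alternative 3:** cut oxazole O1–C5 in the oxidative, biomimetic sense. The tryptamine A5 would be acylated with 6 to the amide A6. The forward key step is a four-electron dehydrogenative cyclisation of A6 with DDQ or at an anode, through the 3-alkylidene-3H-indolium ion and an oxazoline. The chosen plan is better for three reasons: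
- In the chosen route the oxidation equivalents are carried by the nitro and azide nitrogens and leave as nitrite and dinitrogen, so no external oxidant meets the 4-methoxyindole or the pyrrole.
- In the alternative, the oxidant must abstract hydride twice next to the most oxidisable ring of the molecule, in competition with ring oxidation and with capture by water to give A2.
- A5 needs a reduction of 3 that must spare the C–Br bond, and the route is two steps longer.

Key step: step 4

## Route

**Step 1**
Reactants: 1 6-bromo-4-methoxy-1H-indole; 2 (E)-N,N-dimethyl-2-nitroethen-1-amine
Product: 3 6-bromo-4-methoxy-3-[(E)-2-nitroethenyl]-1H-indole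
Conditions: CF3CO2H, CH2Cl2, 0 °C to rt
Reagents that add atoms: none
Why: Acid-mediated nitro-olefination (electrophilic aromatic substitution by addition–elimination): protonated 2 is attacked by C3 of 1, the most nucleophilic carbon and further activated by the 4-methoxy group, and loss of dimethylamine gives the conjugated nitroalkene with the thermodynamically preferred E geometry; the reaction type is well precedented for 4-alkoxyindoles and needs no N-protection.

**Step 2**
Reactants: 3 6-bromo-4-methoxy-3-[(E)-2-nitroethenyl]-1H-indole
Product: 4 6-bromo-4-methoxy-3-(1H-1,2,3-triazol-4-yl)-1H-indole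
Conditions: NaN3 (1.5 equiv), TsOH·H2O (0.3 equiv), DMF, 60 °C
Reagents that add atoms: sodium azide, [Na+].[N-]=[N+]=[N-]
Why: Azide–nitroalkene [3+2] cycloaddition followed by elimination of nitrite, the known route from β-nitrostyrenes to 4-aryl-NH-1,2,3-triazoles; the acid raises the electrophilicity of the push–pull nitroalkene by giving it 3-alkylidene-indolium character, excess azide destroys any nitrous acid before it can nitrosate the indole, and the aryl bromide and N–H are inert.

**Step 3**
Reactants: 5 5-bromo-1H-pyrrole-2-carboxylic acid
Product: 6 5-bromo-1H-pyrrole-2-carbonyl chloride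
Conditions: (COCl)2 (1.2 equiv), DMF (cat.), CH2Cl2, 0 °C to rt; volatiles removed, used at once
Reagents that add atoms: oxalyl chloride, O=C(Cl)C(=O)Cl
Why: Standard acid chloride formation through the catalytic chloroiminium species; the acyl and bromo substituents deactivate the pyrrole ring towards C-acylation or formylation, and the chloride is used crude because NH-pyrrole acid chlorides self-condense on storage.

**Step 4**
Reactants: 4 6-bromo-4-methoxy-3-(1H-1,2,3-triazol-4-yl)-1H-indole; 6 5-bromo-1H-pyrrole-2-carbonyl chloride
Product: 9 6-bromo-3-[2-(5-bromo-1H-pyrrol-2-yl)-1,3-oxazol-5-yl]-4-methoxy-1H-indole, via N2-acyl triazole 7 (not isolated), via N1-acyl triazole 8 (not isolated)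
Conditions: Et3N (1.0 equiv), ClCH2CH2Cl, 0 °C to rt; then CF3SO3H (0.2 equiv), 60 °C
Reagents that add atoms: none
Why: Acylative denitrogenative ring transformation of an NH-1,2,3-triazole into an oxazole: Et3N removes the triazole N–H of 4 (by far the most acidic N–H present, so indole and pyrrole N–H stay untouched) and 6 acylates it to the N2-acyl triazole 7, which equilibrates by acyl transfer with the N1-acyl isomer 8. Under acid, 8 opens by cleavage of N1–N2 (ring–chain tautomerism to the α-diazo N-acylimine, in protonated form a β-amido vinyldiazonium ion) and loses dinitrogen; the cation at the former triazole C4 is a 3-alkylidene-3H-indolium ion stabilised by the indole nitrogen and the 4-methoxy group, so this substrate should open more easily than a phenyl analogue. The amide oxygen then attacks this carbon (1,5-closure of the acylimino carbene or vinyl cation, formally 5-endo) to form O1–C5, and loss of a proton gives the aromatic oxazole 9 and returns the acid. The closest known reaction type is the acid-mediated ring cleavage of N-acylated 4-aryl-NH-1,2,3-triazoles to β-enamido triflates and 2,5-disubstituted oxazoles, the triazole counterpart of the Huisgen conversion of tetrazoles into 1,3,4-oxadiazoles. The oxazole is the only ring closed and no stereocentre is formed. The selectivity needed is regiochemical (2,5- against 2,4-disubstituted oxazole): only acylation at N1, remote from the indolyl group, puts the cationic carbon under the indolyl donor, whereas acylation at N3 is hindered by the peri-methoxyindolyl group and would give an unstabilised cation. Oxygen and not pyrrole nitrogen closes the ring because the pyrrole lone pair is part of the aromatic sextet and its attack would need a six-membered transition state; both C–Br bonds are spectators under these metal-free, redox-neutral conditions.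

## Compound list

1 | 6-bromo-4-methoxy-1H-indole | COc1cc(Br)cc2[nH]ccc12 | starting material
2 | (E)-N,N-dimethyl-2-nitroethen-1-amine | CN(C)/C=C/[N+](=O)[O-] | starting material
3 | 6-bromo-4-methoxy-3-[(E)-2-nitroethenyl]-1H-indole | COc1cc(Br)cc2[nH]cc(/C=C/[N+](=O)[O-])c12 | intermediate
4 | 6-bromo-4-methoxy-3-(1H-1,2,3-triazol-4-yl)-1H-indole | COc1cc(Br)cc2[nH]cc(-c3c[nH]nn3)c12 | intermediate
5 | 5-bromo-1H-pyrrole-2-carboxylic acid | OC(=O)c1ccc(Br)[nH]1 | starting material
6 | 5-bromo-1H-pyrrole-2-carbonyl chloride | ClC(=O)c1ccc(Br)[nH]1 | intermediate
7 | (5-bromo-1H-pyrrol-2-yl)[4-(6-bromo-4-methoxy-1H-indol-3-yl)-2H-1,2,3-triazol-2-yl]methanone | COc1cc(Br)cc2[nH]cc(-c3cnn(C(=O)c4ccc(Br)[nH]4)n3)c12 | intermediate (not isolated)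
8 | (5-bromo-1H-pyrrol-2-yl)[4-(6-bromo-4-methoxy-1H-indol-3-yl)-1H-1,2,3-triazol-1-yl]methanone | COc1cc(Br)cc2[nH]cc(-c3cn(C(=O)c4ccc(Br)[nH]4)nn3)c12 | intermediate (not isolated)
9 | 6-bromo-3-[2-(5-bromo-1H-pyrrol-2-yl)-1,3-oxazol-5-yl]-4-methoxy-1H-indole | COc1cc(Br)cc2[nH]cc(-c3cnc(-c4ccc(Br)[nH]4)o3)c12 | target

## Step count and least certain steps

Total: 4 steps. Longest linear sequence: 3 steps (1 → 3 → 4 → 9); step 3 is a one-step side branch.

**Step 4 (key step).** The most likely failure is that the acyl group rests on N2 and is passed on to adventitious nucleophiles faster than the N1-acyl isomer opens. A second failure is capture of the cationic intermediate by chloride or water instead of by the amide oxygen; acid-induced oligomerisation of the electron-rich indole is a lesser risk. The fallback sets out from 1, uses 6 and comes back at 9. C3 acylation of 1 with chloroacetyl chloride and Et2AlCl in CH2Cl2 at 0 °C should give 1-(6-bromo-4-methoxy-1H-indol-3-yl)-2-chloroethan-1-one F1. Displacement with NaN3 in DMF gives 2-azido-1-(6-bromo-4-methoxy-1H-indol-3-yl)ethan-1-one F2. A one-pot Staudinger reaction with PPh3, N-acylation of the iminophosphorane by 6 in the presence of Et3N, and aza-Wittig-type closure onto the ketone oxygen then give 9.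

**Step 2.** The most likely failure is slow addition of azide to the push–pull nitroalkene, which leaves time for oligomerisation of 3 by conjugate addition or for nitrosation of the indole by liberated nitrous acid. The fallback sets out from 1 and comes back at 4 by an alkyne–azide cycloaddition:
- Vilsmeier–Haack formylation (POCl3, DMF) should give 6-bromo-4-methoxy-1H-indole-3-carbaldehyde F3.
- N-sulfonylation (TsCl, NaH, THF) gives 6-bromo-4-methoxy-1-(4-methylbenzenesulfonyl)-1H-indole-3-carbaldehyde F4.
- Seyferth–Gilbert homologation with the Ohira–Bestmann reagent (K2CO3, MeOH) gives 6-bromo-3-ethynyl-4-methoxy-1-(4-methylbenzenesulfonyl)-1H-indole F5.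
- CuI-catalysed cycloaddition with Me3SiN3 in DMF/MeOH at 100 °C gives 6-bromo-4-methoxy-1-(4-methylbenzenesulfonyl)-3-(1H-1,2,3-triazol-4-yl)-1H-indole F6.
- Removal of the sulfonyl group with Cs2CO3 in THF/MeOH gives 4.

**Step 3.** The most likely failure is self-condensation of the NH-pyrrole acid chloride (loss of HCl to a ketene-type species and dimerisation) during concentration or on contact with base. The fallback sets out from 5 together with 4 and comes back at 7. Direct dehydrative N-acylation of the triazole with N,N'-diisopropylcarbodiimide in CH2Cl2/DMF, as in the carbodiimide preparation of N-acylbenzotriazoles, should form 7 and 8 in the flask without any acid chloride. The acid stage of step 4 then follows.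

## Further compounds

F1 | step 4 | 1-(6-bromo-4-methoxy-1H-indol-3-yl)-2-chloroethan-1-one | COc1cc(Br)cc2[nH]cc(C(=O)CCl)c12
F2 | step 4 | 2-azido-1-(6-bromo-4-methoxy-1H-indol-3-yl)ethan-1-one | COc1cc(Br)cc2[nH]cc(C(=O)CN=[N+]=[N-])c12
F3 | step 2 | 6-bromo-4-methoxy-1H-indole-3-carbaldehyde | COc1cc(Br)cc2[nH]cc(C=O)c12
F4 | step 2 | 6-bromo-4-methoxy-1-(4-methylbenzenesulfonyl)-1H-indole-3-carbaldehyde | COc1cc(Br)cc2n(S(=O)(=O)c3ccc(C)cc3)cc(C=O)c12
F5 | step 2 | 6-bromo-3-ethynyl-4-methoxy-1-(4-methylbenzenesulfonyl)-1H-indole | COc1cc(Br)cc2n(S(=O)(=O)c3ccc(C)cc3)cc(C#C)c12
F6 | step 2 | 6-bromo-4-methoxy-1-(4-methylbenzenesulfonyl)-3-(1H-1,2,3-triazol-4-yl)-1H-indole | COc1cc(Br)cc2n(S(=O)(=O)c3ccc(C)cc3)cc(-c4c[nH]nn4)c12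
F0 | step 3 | none | none
A1 | alternative 1 | 2-amino-1-(6-bromo-4-methoxy-1H-indol-3-yl)ethan-1-one | COc1cc(Br)cc2[nH]cc(C(=O)CN)c12
A2 | alternative 1 | 5-bromo-N-[2-(6-bromo-4-methoxy-1H-indol-3-yl)-2-oxoethyl]-1H-pyrrole-2-carboxamide | COc1cc(Br)cc2[nH]cc(C(=O)CNC(=O)c3ccc(Br)[nH]3)c12
A3 | alternative 2 | 6-bromo-4-methoxy-3-(4,4,5,5-tetramethyl-1,3,2-dioxaborolan-2-yl)-1-(triisopropylsilyl)-1H-indole | COc1cc(Br)cc2c1c(B1OC(C)(C)C(C)(C)O1)cn2[Si](C(C)C)(C(C)C)C(C)C
A4 | alternative 2 | 2-(5-bromo-1H-pyrrol-2-yl)-5-iodo-1,3-oxazole | Brc1ccc(-c2ncc(I)o2)[nH]1
A5 | alternative 3 | 2-(6-bromo-4-methoxy-1H-indol-3-yl)ethan-1-amine | COc1cc(Br)cc2[nH]cc(CCN)c12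
A6 | alternative 3 | 5-bromo-N-[2-(6-bromo-4-methoxy-1H-indol-3-yl)ethyl]-1H-pyrrole-2-carboxamide | COc1cc(Br)cc2[nH]cc(CCNC(=O)c3ccc(Br)[nH]3)c12
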